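## Retrosynthetic overview

1. 8 ⇒ ketol 5 + aldehyde 6: the ester C–O bond and the C3 carbinol are made together by an Evans–Tishchenko-type hydride shift inside hemiacetal 7 (1,3-anti).
2. 5 ⇒ homoallylic alcohol 4: Wacker oxidation of the vinyl group to the methyl ketone.
3. 4 ⇒ aldehyde 1 + (E)-crotylboronate 2: catalytic asymmetric anti-crotylboration sets C1 and C2.
4. No ring is formed; both benzene rings are bought in 1 and 6.

Assumption: the (R)-configured phosphoric acid is taken to send the crotyl group to the Re face of 1, as recalled for other benzaldehydes; the configuration of 4 is confirmed once by Mosher ester analysis.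

## Route

Step 1
Reactants: 1 3,4,5-trimethoxybenzaldehyde; 2 (E)-crotylboronic acid pinacol ester
Product: 4 (1R,2R)-2-methyl-1-(3,4,5-trimethoxyphenyl)but-3-en-1-ol, via pinacol borate ester 3 (not isolated)
Conditions: 2 (1.3 equiv), (R)-TRIP [(R)-3,3′-bis(2,4,6-triisopropylphenyl)-1,1′-binaphthyl-2,2′-diyl hydrogen phosphate] (5 mol %), toluene, −30 °C, 24 h; then aq. NaHCO3, rt
Reagents that add atoms: (E)-crotylboronic acid pinacol ester (compound 2), C/C=C/CB1OC(C)(C)C(C)(C)O1
Why: Chiral phosphoric acid-catalysed crotylboration (asymmetric allylboration) runs through a closed six-membered chair in which the acid is hydrogen-bonded to a boronate oxygen, so the (E)-crotyl geometry gives the 1,2-anti relationship and the (R)-catalyst exposes the Re face of the aldehyde, setting C1 (R) and C2 (R) together.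

Step 2
Reactants: 4 (1R,2R)-2-methyl-1-(3,4,5-trimethoxyphenyl)but-3-en-1-ol
Product: 5 (3S,4R)-4-hydroxy-3-methyl-4-(3,4,5-trimethoxyphenyl)butan-2-one
Conditions: PdCl2 (10 mol %), CuCl (30 mol %), O2 (1 atm), DMF/H2O 7:1, 25 °C, 24 h
Reagents that add atoms: water, O
Why: Tsuji–Wacker oxidation: Markovnikov hydroxypalladation of the terminal alkene by divalent palladium and β-hydride elimination give the methyl ketone while CuCl/O2 turn the catalyst over, and the near-neutral medium leaves the free benzylic alcohol and the adjacent stereocentre untouched (no new stereocentre).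

Step 3
Reactants: 5 (3S,4R)-4-hydroxy-3-methyl-4-(3,4,5-trimethoxyphenyl)butan-2-one; 6 3,4-dimethoxybenzaldehyde
Product: 8 (1R,2R,3S)-3-hydroxy-2-methyl-1-(3,4,5-trimethoxyphenyl)butyl 3,4-dimethoxybenzoate, via hemiacetal 7 (not isolated)
Conditions: Sm[N(SiMe3)2]3 (10 mol %) and 2,6-di-tert-butyl-4-methylphenol (50 mol %) premixed in THF, rt, 30 min, to give Sm(OC6H2-2,6-tBu2-4-Me)3 plus free phenol; then 5 and 6 (2.5 equiv), THF, −10 °C, 6–12 h; pH 7 phosphate buffer at −10 °C; chromatography on neutral silica
Reagents that add atoms: 3,4-dimethoxybenzaldehyde (compound 6), COc1ccc(C=O)cc1OC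
Why: Proposed new method: an Evans–Tishchenko reduction catalysed by a halide-free trivalent samarium tris(aryloxide) instead of SmI2-derived iodosamarium alkoxides, in which the carbinol of 5 adds to samarium-bound 6 to give hemiacetal 7, an aryloxide ligand takes the hemiacetal proton, and the samarium hemiacetalate passes its C–H hydride to the chelated ketone through a six-membered chair (aryl and methyl equatorial), which forms the ester C–O bond on the benzylic oxygen and sets C3 of the butyl chain as S (1,3-anti), after which the phenol protonates the product alkoxide so that neither a samarium aldolate (retro-aldol) nor a product alkoxide (acyl migration) builds up; the closest known reaction type is the SmI2-catalysed Evans–Tishchenko reaction of β-hydroxy ketones, together with lanthanide alkoxide Tishchenko and Meerwein–Ponndorf–Verley hydride transfers.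

## Compound list

1 | 3,4,5-trimethoxybenzaldehyde | COc1cc(C=O)cc(OC)c1OC | starting material
2 | (E)-crotylboronic acid pinacol ester, 2-[(2E)-but-2-en-1-yl]-4,4,5,5-tetramethyl-1,3,2-dioxaborolane | C/C=C/CB1OC(C)(C)C(C)(C)O1 | starting material
3 | 2-{[(1R,2R)-2-methyl-1-(3,4,5-trimethoxyphenyl)but-3-en-1-yl]oxy}-4,4,5,5-tetramethyl-1,3,2-dioxaborolane (pinacol borate ester of 4) | CC1(C)OB(O[C@@H](c2cc(OC)c(OC)c(OC)c2)[C@H](C)C=C)OC1(C)C | intermediate
4 | (1R,2R)-2-methyl-1-(3,4,5-trimethoxyphenyl)but-3-en-1-ol (anti homoallylic alcohol) | O[C@@H](c1cc(OC)c(OC)c(OC)c1)[C@H](C)C=C | intermediate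
5 | (3S,4R)-4-hydroxy-3-methyl-4-(3,4,5-trimethoxyphenyl)butan-2-one (anti ketol) | O[C@@H](c1cc(OC)c(OC)c(OC)c1)[C@H](C)C(C)=O | intermediate
6 | 3,4-dimethoxybenzaldehyde (veratraldehyde) | COc1ccc(C=O)cc1OC | starting material
7 | (3S,4R)-4-[(3,4-dimethoxyphenyl)(hydroxy)methoxy]-3-methyl-4-(3,4,5-trimethoxyphenyl)butan-2-one (hemiacetal of 5 and 6, either configuration at the hemiacetal carbon, samarium-bound in the flask) | COc1ccc(C(O)O[C@@H](c2cc(OC)c(OC)c(OC)c2)[C@H](C)C(C)=O)cc1OC | intermediate
8 | (1R,2R,3S)-3-hydroxy-2-methyl-1-(3,4,5-trimethoxyphenyl)butyl 3,4-dimethoxybenzoate | COc1ccc(C(=O)O[C@@H](c2cc(OC)c(OC)c(OC)c2)[C@H](C)[C@H](C)O)cc1OC | target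

## Step count and risks

Total step count: 3. Longest linear sequence: 3 steps (1 → 4 → 5 → 8).

**Step 3 (most likely to fail; the proposed new method).** The bulky aryloxide catalyst may turn over slowly with the electron-rich, weakly electrophilic aldehyde 6. Tishchenko dimerisation of 6, retro-aldol cleavage of the benzylic ketol and migration of the ester to the new hydroxyl are the side paths to watch. The fallback uses known chemistry, sets out from 5 and comes back at 8. Ketol 5 is acylated with 3,4-dimethoxybenzoyl chloride (pyridine, DMAP 5 mol %, CH2Cl2, 0 °C) to the β-acyloxy ketone (1R,2S)-2-methyl-3-oxo-1-(3,4,5-trimethoxyphenyl)butyl 3,4-dimethoxybenzoate F1. F1 is then reduced with BH3·SMe2 and (R)-2-methyl-CBS-oxazaborolidine (20 mol %, THF, −20 °C, methanol quench), a Corey–Bakshi–Shibata reduction in which reagent control favours the (S)-carbinol, giving 8. Here the ester bond is made by plain acylation and C3 is set by an external hydride.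

**Step 2.** The free homoallylic hydroxyl can erode the ketone-versus-aldehyde selectivity, and the β-hydroxy ketone can dehydrate or epimerise if acid builds up. The fallback sets out from 1, comes back at 5 and avoids the alkene oxidation altogether.
- A MgCl2-catalysed anti-aldol reaction of 1 with (R)-4-benzyl-3-propionyl-1,3-oxazolidin-2-one (MgCl2 10 mol %, Et3N, Me3SiCl, EtOAc, rt) gives the silyl ether (4R)-4-benzyl-3-[(2S,3R)-2-methyl-3-(3,4,5-trimethoxyphenyl)-3-[(trimethylsilyl)oxy]propanoyl]-1,3-oxazolidin-2-one F2.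
- Trifluoroacetic acid in methanol frees the aldol (4R)-4-benzyl-3-[(2S,3R)-3-hydroxy-2-methyl-3-(3,4,5-trimethoxyphenyl)propanoyl]-1,3-oxazolidin-2-one F3.
- AlMe3 and N,O-dimethylhydroxylamine hydrochloride (CH2Cl2, 0 °C) give the Weinreb amide (2S,3R)-3-hydroxy-N-methoxy-N,2-dimethyl-3-(3,4,5-trimethoxyphenyl)propanamide F4.
- MeMgBr (3 equiv, THF, 0 °C) turns F4 into 5.

**Step 1.** The crowded, electron-rich aldehyde may react slowly at −30 °C, the enantiomeric excess may fall short, or the sense of induction may differ from the assumption. The fallback sets out from 1 and comes back at 4 by a different carbon–carbon bond-forming mechanism, an iridium-catalysed transfer-hydrogenative anti-crotylation (Krische type). Conditions: [Ir(cod)Cl]2 (2.5 mol %), SEGPHOS (5 mol %, the enantiomer that gives (1R,2R)-4 in a test run), 4-cyano-3-nitrobenzoic acid (10 mol %), Cs2CO3 (20 mol %), but-3-en-2-yl acetate (2 equiv), isopropanol (2 equiv), THF, 90 °C. A nucleophilic π-allyliridium species replaces the allylboronate; new compounds: none F0.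

Further compounds
F1 | step 3 | (1R,2S)-2-methyl-3-oxo-1-(3,4,5-trimethoxyphenyl)butyl 3,4-dimethoxybenzoate | COc1ccc(C(=O)O[C@@H](c2cc(OC)c(OC)c(OC)c2)[C@H](C)C(C)=O)cc1OC
F2 | step 2 | (4R)-4-benzyl-3-[(2S,3R)-2-methyl-3-(3,4,5-trimethoxyphenyl)-3-[(trimethylsilyl)oxy]propanoyl]-1,3-oxazolidin-2-one | C[Si](C)(C)O[C@@H](c1cc(OC)c(OC)c(OC)c1)[C@H](C)C(=O)N1[C@H](Cc2ccccc2)COC1=O
F3 | step 2 | (4R)-4-benzyl-3-[(2S,3R)-3-hydroxy-2-methyl-3-(3,4,5-trimethoxyphenyl)propanoyl]-1,3-oxazolidin-2-one | O[C@@H](c1cc(OC)c(OC)c(OC)c1)[C@H](C)C(=O)N1[C@H](Cc2ccccc2)COC1=O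
F4 | step 2 | (2S,3R)-3-hydroxy-N-methoxy-N,2-dimethyl-3-(3,4,5-trimethoxyphenyl)propanamide | O[C@@H](c1cc(OC)c(OC)c(OC)c1)[C@H](C)C(=O)N(C)OC
F0 | step 1 | none | none
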